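**Retrosynthetic overview**
- The target is cut at the C15 ester into (E)-ferulic acid (from catechol, MeI and acrylic acid by bromination and Heck coupling) and (13R)-labd-7-ene-2α,15-diol; the two are joined last by a primary-selective Mitsunobu esterification.
- In the diol, the 2α-OH comes from α-face hydroboration of a C2=C3 alkene, and the C8-methyl/C7=C8 unit comes from a C8 ketone by Shapiro methylation.
- Key step: ring B is formed last by a one-carbon semipinacol ring expansion of a trans-hydrindanone adduct, in which C10 shifts from C8 to C9 and C9 arrives carrying the whole C11–C15 side chain.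
- The trans-hydrindenone comes from 2-methylcyclopent-2-enone by enantioselective conjugate reverse prenylation, enolate allylation and ring-closing metathesis; the side-chain donor comes from 4-methylcyclohexanone by a desymmetrising Baeyer–Villiger ring expansion.
- Ring order: the cyclopentane is bought, ring A is closed by metathesis, ring B is made by ring expansion; the arene comes from catechol.

Assumption: the SMILES is read as (13R)-2α-hydroxylabd-7-en-15-yl (E)-ferulate with the normal labdane configuration (2S,5S,9S,10S); for each chiral catalyst the enantiomer that gives the stated product is used.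

Step 1
Reactants: 1 1-chloro-3-methylbut-2-ene (prenyl chloride)
Product: 3 trimethyl(3-methylbut-2-en-1-yl)silane (prenyltrimethylsilane), via prenylmagnesium chloride 2 (not isolated)
Conditions: Mg turnings, Me3SiCl, THF, 0 → 20 °C (Barbier mode)
Reagents that add atoms: chlorotrimethylsilane, C[Si](C)(C)Cl
Why: Barbier-type Grignard formation and silylation at the less hindered primary terminus of the allylic Grignard give the prenylsilane that later reacts through its γ-carbon as a reverse-prenyl donor; no stereocentre is formed.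

Step 2
Reactants: 3 prenyltrimethylsilane; 4 2-methylcyclopent-2-en-1-one; 5 3-bromoprop-1-ene (allyl bromide)
Product: 8 (2S,3S)-2-methyl-3-(2-methylbut-3-en-2-yl)-2-(prop-2-en-1-yl)cyclopentan-1-one, via silyl enol ether 6 (not isolated), via lithium enolate 7 (not isolated)
Conditions: 3 (1.5 equiv), chiral BINOL-derived imidodiphosphorimidate (IDPi) acid (2 mol %), toluene, −60 °C; evaporate; then MeLi (1.0 equiv), THF, 0 °C; then 5, DMPU, −78 → 0 °C
Reagents that add atoms: none
Why: Proposed new method: an enantioselective conjugate Hosomi–Sakurai reverse prenylation under silylium-based asymmetric counteranion-directed catalysis, in which the IDPi acid is silylated by 3, the Me3Si+/IDPi− pair O-silylates enone 4, 3 attacks the β-carbon through its γ-carbon (SE2′) inside the confined chiral anion to create the quaternary C4 and the C5 stereocentre (3S in 6), and the β-silyl cation returns Me3Si+ to the catalyst to release 6 (closest known reactions: IDPi-catalysed Mukaiyama–Michael additions and aldehyde Hosomi–Sakurai allylations, and the achiral Tf2NH-catalysed conjugate allylation of enones), after which the known regiospecific MeLi cleavage to enolate 7 and allylation anti to the bulky C3 substituent set the quaternary centre (future C10) with allyl trans and methyl cis to the tert-alkyl group.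

Step 3
Reactants: 8 (2S,3S)-2-methyl-3-(2-methylbut-3-en-2-yl)-2-(prop-2-en-1-yl)cyclopentan-1-one
Product: 9 (3aS,7aS)-4,4,7a-trimethyl-2,3,3a,4,7,7a-hexahydro-1H-inden-1-one
Conditions: second-generation Grubbs catalyst (H2IMes)(PCy3)Cl2Ru=CHPh (3 mol %), CH2Cl2 (0.01 M), 40 °C
Reagents that add atoms: none
Why: ring-closing metathesis of the vinyl and allyl groups, held trans on adjacent ring carbons, closes ring A as a cyclohexene and gives the trans ring fusion (future 5α-H and 10β-Me) without touching either stereocentre.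

Step 4
Reactants: 10 4-methylcyclohexan-1-one
Product: 11 (5R)-5-methyloxepan-2-one
Conditions: m-CPBA, Sc(OTf)3 (5 mol %), chiral N,N′-dioxide ligand (6 mol %), EtOAc, −20 °C
Reagents that add atoms: 3-chloroperoxybenzoic acid, OOC(=O)c1cccc(Cl)c1
Why: catalytic asymmetric Baeyer–Villiger oxidation (a desymmetrising ring expansion), in which the chiral Sc(OTf)3–N,N′-dioxide complex selects one of the two enantiotopic ring CH2 groups for migration in the Criegee adduct so that the methyl-bearing carbon (future C13) is R.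

Step 5
Reactants: 11 (5R)-5-methyloxepan-2-one
Product: 13 (3R)-3-methyl-6,6-bis(phenylselanyl)hexan-1-ol, via aluminium lactolate 12 (not isolated)
Conditions: iBu2AlH (1.05 equiv), CH2Cl2, −78 °C; then PhSeH (2.5 equiv), BF3·OEt2, −78 → 0 °C; aqueous work-up
Reagents that add atoms: benzeneselenol, [SeH]c1ccccc1
Why: half-reduction of the lactone followed by Lewis-acid selenoacetalisation (analogous to thioacetal formation from lactols) opens the ring, frees the C15 hydroxyl and turns the former carbonyl carbon into the future C9 as a bis(selenide), while C13 is not involved.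

Step 6
Reactants: 13 (3R)-3-methyl-6,6-bis(phenylselanyl)hexan-1-ol; 9 (3aS,7aS)-4,4,7a-trimethyl-2,3,3a,4,7,7a-hexahydro-1H-inden-1-one
Product: 15 (3aS,7aS)-1-[(4R)-6-hydroxy-4-methyl-1-(phenylselanyl)hexyl]-4,4,7a-trimethyl-2,3,3a,4,7,7a-hexahydro-1H-inden-1-ol (mixture at the two new centres), via dilithio selenide 14 (not isolated)
Conditions: nBuLi (2.1 equiv), THF, −78 °C; then 9, −78 °C; H2O
Reagents that add atoms: none
Why: Se/Li exchange gives a weakly basic but very nucleophilic α-selenoalkyllithium that adds to the hindered, enolisable ketone (1,2-addition, C8–C9 bond) from the face opposite the angular methyl; the new C8 and C9 centres form as a mixture that does not matter, because C8 becomes a carbonyl and C9 is equilibrated in step 7.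

Step 7
Reactants: 15 β-hydroxy selenide
Product: 17 (1R,4aS,8aS)-1-[(3R)-5-hydroxy-3-methylpentyl]-5,5,8a-trimethyl-3,4,4a,5,8,8a-hexahydronaphthalen-2(1H)-one [(13R)-15-hydroxy-17-norlabd-2-en-8-one; 5α-H/9α-H/10β-Me], via C9-epimeric ketone 16 (not isolated)
Conditions: AgBF4 (1.5 equiv), basic Al2O3, CH2Cl2, 20 °C; then DBU (0.2 equiv), 20 °C
Reagents that add atoms: none
Why: Krief-type semipinacol ring expansion (a 1,2-alkyl shift), in which Ag+ turns the PhSe group on C9 into a leaving group and the antiperiplanar, more substituted ring carbon C10 shifts from C8 to C9 with retention at C10 (quaternary-carbon migration is the usual preference in selenium-triggered expansions and is helped by release of trans-hydrindane strain), so that ring B closes, the C9–C10 bond forms and the C8 ketone appears; DBU then equilibrates C9 to the equatorial 9β side chain.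

Step 8
Reactants: 17 (13R)-15-hydroxy-17-norlabd-2-en-8-one
Product: 18 N′-[(1R,4aS,8aS)-1-[(3R)-5-hydroxy-3-methylpentyl]-5,5,8a-trimethyl-3,4,4a,5,8,8a-hexahydronaphthalen-2(1H)-ylidene]-2,4,6-tri(propan-2-yl)benzenesulfonohydrazide
Conditions: 2,4,6-iPr3C6H2SO2NHNH2 (1.2 equiv), HCl (cat.), THF, 20 °C
Reagents that add atoms: 2,4,6-tri(propan-2-yl)benzenesulfonohydrazide, CC(C)c1cc(C(C)C)c(S(=O)(=O)NN)c(C(C)C)c1
Why: acid-catalysed hydrazone condensation at the only carbonyl, with the arylsulfonyl group lying anti to the more substituted C9 side; any C9 epimerisation returns the same equatorial isomer.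

Step 9
Reactants: 18 trisylhydrazone
Product: 20 (3R)-3-methyl-5-[(1S,4aS,8aR)-2,5,5,8a-tetramethyl-1,4,4a,5,8,8a-hexahydronaphthalen-1-yl]pentan-1-ol [(13R)-labda-2,7-dien-15-ol], via vinyllithium 19 (not isolated)
Conditions: nBuLi (3.1 equiv), THF/TMEDA, −78 → 0 °C; then MeI (1.5 equiv), −78 → 0 °C; H2O
Reagents that add atoms: iodomethane, CI
Why: Shapiro reaction, in which (after OH and NH deprotonation) the third equivalent of base removes a C7 proton on the less substituted side syn to the sulfonamide, loss of sulfinate and N2 gives the C8 vinyllithium with the C7=C8 bond fixed, and MeI installs C17 regiospecifically without touching C9.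

Step 10
Reactants: 20 (13R)-labda-2,7-dien-15-ol
Product: 22 (13R)-labd-7-ene-2α,15-diol [(2S,5S,9S,10S,13R)], via bis-borane adduct 21 (not isolated)
Conditions: 9-BBN (2.2 equiv), THF, 60 °C; then NaOH (aq), H2O2, 0 → 20 °C
Reagents that add atoms: hydrogen peroxide, OO
Why: hydroboration–oxidation, in which bulky 9-BBN selects the cis-disubstituted C2=C3 alkene over the hindered trisubstituted C7=C8 alkene, puts boron on C2 (away from the neopentyl C3) from the α face opposite the axial 4β- and 10β-methyl groups, and oxidation with retention gives the equatorial 2α-OH (2S).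

Step 11
Reactants: 23 benzene-1,2-diol (catechol, 2 equiv)
Product: 24 2-methoxyphenol
Conditions: MeI (1.0 equiv), K2CO3, acetone, 56 °C
Reagents that add atoms: iodomethane, CI
Why: Williamson mono-O-methylation, with excess catechol suppressing the dimethyl ether.

Step 12
Reactants: 24 2-methoxyphenol
Product: 25 4-bromo-2-methoxyphenol
Conditions: NBS (1.0 equiv), MeCN, 0 °C
Reagents that add atoms: N-bromosuccinimide, O=C1CCC(=O)N1Br
Why: electrophilic aromatic bromination, directed para to the stronger donor (OH).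

Step 13
Reactants: 25 4-bromo-2-methoxyphenol; 26 prop-2-enoic acid (acrylic acid)
Product: 27 (2E)-3-(4-hydroxy-3-methoxyphenyl)prop-2-enoic acid (ferulic acid)
Conditions: Pd(OAc)2 (1 mol %), P(o-tol)3 (4 mol %), Et3N (3 equiv), MeCN, 100 °C; then HCl (aq)
Reagents that add atoms: none
Why: Mizoroki–Heck reaction, in which syn-insertion and syn-β-hydride elimination give the (E)-cinnamic acid; the free phenol and acid are carried as their ammonium salts.

Step 14
Reactants: 22 (13R)-labd-7-ene-2α,15-diol; 27 ferulic acid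
Product: 28 (13R)-2α-hydroxylabd-7-en-15-yl (E)-ferulate (CNP0175017.1)
Conditions: PPh3 (1.2 equiv), iPrO2CN=NCO2iPr (1.2 equiv), THF, 0 → 20 °C
Reagents that add atoms: none
Why: Mitsunobu esterification, in which the carboxylic acid (far more acidic than the phenol) is the nucleophile and only the unhindered primary C15 alcohol is activated, so the hindered secondary 2α-OH and the phenol stay free and no stereocentre is touched.

**Compound list**
1 | 1-chloro-3-methylbut-2-ene | CC(C)=CCCl | starting material
2 | (3-methylbut-2-en-1-yl)magnesium chloride | CC(C)=CC[Mg]Cl | intermediate (not isolated)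
3 | trimethyl(3-methylbut-2-en-1-yl)silane | CC(C)=CC[Si](C)(C)C | intermediate
4 | 2-methylcyclopent-2-en-1-one | CC1=CCCC1=O | starting material
5 | 3-bromoprop-1-ene | C=CCBr | starting material
6 | (S)-trimethyl{[2-methyl-3-(2-methylbut-3-en-2-yl)cyclopent-1-en-1-yl]oxy}silane | C[Si](C)(C)OC1=C(C)[C@H](C(C)(C)C=C)CC1 | intermediate (not isolated)
7 | lithium (S)-2-methyl-3-(2-methylbut-3-en-2-yl)cyclopent-1-en-1-olate | [Li]OC1=C(C)[C@H](C(C)(C)C=C)CC1 | intermediate (not isolated)
8 | (2S,3S)-2-methyl-3-(2-methylbut-3-en-2-yl)-2-(prop-2-en-1-yl)cyclopentan-1-one | O=C1CC[C@@H](C(C)(C)C=C)[C@]1(C)CC=C | intermediate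
9 | (3aS,7aS)-4,4,7a-trimethyl-2,3,3a,4,7,7a-hexahydro-1H-inden-1-one (trans-fused) | O=C1CC[C@H]2C(C)(C)C=CC[C@]12C | intermediate
10 | 4-methylcyclohexan-1-one | CC1CCC(=O)CC1 | starting material
11 | (5R)-5-methyloxepan-2-one | O=C1CC[C@@H](C)CCO1 | intermediate
12 | diisobutylaluminium (5R)-5-methyloxepan-2-olate | CC(C)C[Al](CC(C)C)OC1CC[C@@H](C)CCO1 | intermediate (not isolated)
13 | (3R)-3-methyl-6,6-bis(phenylselanyl)hexan-1-ol | OCC[C@H](C)CCC([Se]c1ccccc1)[Se]c1ccccc1 | intermediate
14 | lithium (3R)-6-lithio-3-methyl-6-(phenylselanyl)hexan-1-olate | [Li]OCC[C@H](C)CCC([Li])[Se]c1ccccc1 | intermediate (not isolated)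
15 | (3aS,7aS)-1-[(4R)-6-hydroxy-4-methyl-1-(phenylselanyl)hexyl]-4,4,7a-trimethyl-2,3,3a,4,7,7a-hexahydro-1H-inden-1-ol (epimers at the carbinol and selenide carbons) | OCC[C@H](C)CCC([Se]c1ccccc1)C1(O)CC[C@H]2C(C)(C)C=CC[C@]12C | intermediate
16 | (1S,4aS,8aS)-1-[(3R)-5-hydroxy-3-methylpentyl]-5,5,8a-trimethyl-3,4,4a,5,8,8a-hexahydronaphthalen-2(1H)-one (C9 epimer of 17) | OCC[C@H](C)CC[C@@H]1C(=O)CC[C@H]2C(C)(C)C=CC[C@]12C | intermediate (not isolated)
17 | (1R,4aS,8aS)-1-[(3R)-5-hydroxy-3-methylpentyl]-5,5,8a-trimethyl-3,4,4a,5,8,8a-hexahydronaphthalen-2(1H)-one | OCC[C@H](C)CC[C@H]1C(=O)CC[C@H]2C(C)(C)C=CC[C@]12C | intermediate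
18 | 2,4,6-tri(propan-2-yl)benzenesulfonyl hydrazone of 17 | OCC[C@H](C)CC[C@H]1C(=NNS(=O)(=O)c3c(C(C)C)cc(C(C)C)cc3C(C)C)CC[C@H]2C(C)(C)C=CC[C@]12C | intermediate
19 | C8 vinyllithium (lithium alkoxide) from 18 | [Li]OCC[C@H](C)CC[C@H]1C([Li])=CC[C@H]2C(C)(C)C=CC[C@]12C | intermediate (not isolated)
20 | (13R)-labda-2,7-dien-15-ol; (3R)-3-methyl-5-[(1S,4aS,8aR)-2,5,5,8a-tetramethyl-1,4,4a,5,8,8a-hexahydronaphthalen-1-yl]pentan-1-ol | OCC[C@H](C)CC[C@H]1C(C)=CC[C@H]2C(C)(C)C=CC[C@]12C | intermediate
21 | 2α-(9-borabicyclo[3.3.1]nonan-9-yl)labd-7-en-15-yl 9-borabicyclo[3.3.1]nonane-9-borinate | B1(OCC[C@H](C)CC[C@H]2C(C)=CC[C@H]3C(C)(C)C[C@H](B4C5CCCC4CCC5)C[C@]23C)C2CCCC1CCC2 | intermediate (not isolated)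
22 | (2S,5S,9S,10S,13R)-labd-7-ene-2,15-diol (2α-OH) | OCC[C@H](C)CC[C@H]1C(C)=CC[C@H]2C(C)(C)C[C@H](O)C[C@]12C | intermediate
23 | benzene-1,2-diol | Oc1ccccc1O | starting material
24 | 2-methoxyphenol | COc1ccccc1O | intermediate
25 | 4-bromo-2-methoxyphenol | COc1cc(Br)ccc1O | intermediate
26 | prop-2-enoic acid | C=CC(=O)O | starting material
27 | (2E)-3-(4-hydroxy-3-methoxyphenyl)prop-2-enoic acid | COc1cc(/C=C/C(=O)O)ccc1O | intermediate
28 | (13R)-2α-hydroxylabd-7-en-15-yl (E)-ferulate | COc1cc(/C=C/C(=O)OCC[C@H](C)CC[C@H]2C(C)=CC[C@H]3C(C)(C)C[C@H](O)C[C@]23C)ccc1O | target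

**Step count**
Total: 14 steps. Longest linear sequence: 9 steps (1, 2, 3, 6, 7, 8, 9, 10, 14).

**Steps most likely to fail, with fallbacks**

Step 2 (the proposed new reaction). The risks are low enantioselectivity with the α-methyl enone and a racemic background reaction. The fallback uses known chemistry and switches from asymmetric catalysis to resolution. It sets out from 3 and 4. Tf2NH (1 mol %) in CH2Cl2 at −78 °C gives the racemic conjugate allylation product, that is 6 together with the enantiomeric silyl enol ether F1. The same MeLi/allyl bromide sequence (through 7 and the enantiomeric lithium enolate F2) gives racemic ketone, 8 plus the (2R,3R)-ketone F3. Metathesis as in step 3 gives racemic bicycle, 9 plus the (3aR,7aR)-hydrindenone F4. Preparative supercritical-fluid chromatography on a chiral polysaccharide phase removes F4, and the route is rejoined at 9.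

Step 7 (ring expansion). The risks are epoxide formation at the secondary selenide carbon and competing migration of the CH2 carbon C7. The fallback triggers the same shift from an allylic alcohol instead of a selenonium ion and sets out from 15. H2O2/pyridine in CH2Cl2 gives the selenoxide F5, which eliminates away from the hydroxyl to the (E)-allylic alcohol F6. NBS in CH2Cl2 at −20 °C then brings about a bromonium-induced semipinacol ring expansion to the β-bromo ketone F7. Bu3SnH/AIBN in benzene at 80 °C removes bromine, and DBU equilibrates C9. The route is rejoined at 17.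

Step 10 (hydroboration). The risk is competing hydroboration of the C7=C8 alkene. The fallback changes the order so that the borane meets only one reactive alkene; it sets out from 17 and also replaces steps 8 and 9. TBSCl/imidazole gives the silyl ether F8. KN(SiMe3)2 and N-(5-chloropyridin-2-yl)triflimide at −78 °C give the C7=C8 enol triflate F9, which is inert to boranes. 9-BBN adds to the C2=C3 alkene to give the borane adduct F10, and NaBO3 oxidises it to the 2α-hydroxy triflate F11. MeMgBr with Fe(acac)3 (5 mol %) in THF/NMP at −20 °C gives the C8-methyl silyl ether F12. Bu4NF removes the silyl group, and the route is rejoined at 22.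

**Further compounds**
F1 | step 2 | (R)-trimethyl{[2-methyl-3-(2-methylbut-3-en-2-yl)cyclopent-1-en-1-yl]oxy}silane (enantiomer of 6) | C[Si](C)(C)OC1=C(C)[C@@H](C(C)(C)C=C)CC1
F2 | step 2 | lithium (R)-2-methyl-3-(2-methylbut-3-en-2-yl)cyclopent-1-en-1-olate (enantiomer of 7) | [Li]OC1=C(C)[C@@H](C(C)(C)C=C)CC1
F3 | step 2 | (2R,3R)-2-methyl-3-(2-methylbut-3-en-2-yl)-2-(prop-2-en-1-yl)cyclopentan-1-one (enantiomer of 8) | O=C1CC[C@H](C(C)(C)C=C)[C@@]1(C)CC=C
F4 | step 2 | (3aR,7aR)-4,4,7a-trimethyl-2,3,3a,4,7,7a-hexahydro-1H-inden-1-one (enantiomer of 9) | O=C1CC[C@@H]2C(C)(C)C=CC[C@@]12C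
F5 | step 7 | selenoxide of 15 | OCC[C@H](C)CCC([Se](=O)c1ccccc1)C1(O)CC[C@H]2C(C)(C)C=CC[C@]12C
F6 | step 7 | (3aS,7aS)-1-[(1E,4R)-6-hydroxy-4-methylhex-1-en-1-yl]-4,4,7a-trimethyl-2,3,3a,4,7,7a-hexahydro-1H-inden-1-ol | OCC[C@H](C)C/C=C/C1(O)CC[C@H]2C(C)(C)C=CC[C@]12C
F7 | step 7 | 11-bromo-15-hydroxy-17-norlabd-2-en-8-one (mixture at C9 and C11; C13 as in 17) | OCC[C@H](C)CC(Br)C1C(=O)CC[C@H]2C(C)(C)C=CC[C@]12C
F8 | step 10 | tert-butyldimethylsilyl ether of 17 | CC(C)(C)[Si](C)(C)OCC[C@H](C)CC[C@H]1C(=O)CC[C@H]2C(C)(C)C=CC[C@]12C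
F9 | step 10 | 15-(tert-butyldimethylsilyloxy)-17-norlabda-2,7-dien-8-yl trifluoromethanesulfonate | CC(C)(C)[Si](C)(C)OCC[C@H](C)CC[C@H]1C(OS(=O)(=O)C(F)(F)F)=CC[C@H]2C(C)(C)C=CC[C@]12C
F10 | step 10 | 2α-(9-borabicyclo[3.3.1]nonan-9-yl) adduct of F9 | CC(C)(C)[Si](C)(C)OCC[C@H](C)CC[C@H]1C(OS(=O)(=O)C(F)(F)F)=CC[C@H]2C(C)(C)C[C@H](B3C4CCCC3CCC4)C[C@]12C
F11 | step 10 | 15-(tert-butyldimethylsilyloxy)-2α-hydroxy-17-norlabd-7-en-8-yl trifluoromethanesulfonate | CC(C)(C)[Si](C)(C)OCC[C@H](C)CC[C@H]1C(OS(=O)(=O)C(F)(F)F)=CC[C@H]2C(C)(C)C[C@H](O)C[C@]12C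
F12 | step 10 | (13R)-15-(tert-butyldimethylsilyloxy)labd-7-en-2α-ol | CC(C)(C)[Si](C)(C)OCC[C@H](C)CC[C@H]1C(C)=CC[C@H]2C(C)(C)C[C@H](O)C[C@]12C
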